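## The problem

Atoms are numbered along the chain: C1 is the lactone carbonyl, C5 the lactone carbinol carbon, C6 the free carbinol, C7–C10 the oxolane carbons (ring oxygen between C7 and C10), C11 the acylated carbinol and C12 the methyl group.

The target carries two oxygen heterocycles that are not fused: a 5,6-dihydro-2H-pyran-2-one (C1–C5) and a 2,5-cis-disubstituted oxolane (C7–C10), joined through the free carbinol C6, with a (Z)-4-methoxycinnamate on O11. Five stereocentres have to be set (5R, 6S, 7R, 10S, 11S). They fall into two groups, the anti C5/C6 diol on one side of the ring and the threo C10/C11 pair on the other. Neither group can control the other except through the ring: C10 can pass its configuration to C7 only if ring formation is 2,5-cis-selective. Three functions limit the reagents: the Z-cinnamate isomerises under light, nucleophilic catalysts or strong acid; the unsaturated δ-lactone is a Michael acceptor and does not survive base; and O6 must stay free while O11 is acylated, so the two secondary hydroxyls have to be told apart from the start. The feature that opens the route is that C9–C12, with threo oxygens on C10 and C11, is the carbon skeleton of D-threonine, with the carboxyl carbon as C9. The α-hydroxy acid derived from it can be condensed with a C3–C7 aldehyde to a 1,3-dioxolan-4-one in which the O–C7 ring bond already exists as an acetal bond. Methylenation of the lactone carbonyl then supplies C8, and an oxygen-to-carbon rearrangement forms C7–C8 and the oxolane, at the price of a carbonyl at C9 that must be removed afterwards.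

## Retrosynthesis

TBS = tert-butyldimethylsilyl throughout.

**23 ⇒ 21 (through 22).** The lactone acyl–oxygen bond O5–C1 and the two O–Si bonds are cut together. The unsaturated lactone is the most base- and nucleophile-sensitive part of the molecule, so it is formed last and under acid. With the Z C2=C3 alkene already in place, the freed C5 hydroxyl of 22 can only close the six-membered ring. The neighbouring option, a metathesis closure of a C5 acrylate, would require O5 and O6 to be differentiated, which this cut avoids. The forward step must remove two secondary silyl ethers without touching the Z-cinnamate.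

**21 ⇒ 18 + 20.** The C11 ester C–O bond is cut. The Z-cinnamoyl unit enters as one piece, acid 20, after all ozone, hydride, radical and strong-base steps are over; it would survive none of them. Acid 20 goes back in one step to the arylpropiolic acid 19 by syn semi-hydrogenation, which fixes the Z geometry before the unit meets the main chain. The forward esterification must not isomerise the acyl donor.

**18 ⇒ 17 ⇒ 15 ⇒ 14.** The C2=C3 double bond is cut by a Z-selective phosphonate olefination of aldehyde 17. C3 of 17 comes from the terminal alkene of 15 by ozonolysis. The C11 hydroxyl of 15 is unmasked from benzyl ether 14 by electron-transfer debenzylation. This is placed before any enoate exists, when the only other π-system is an isolated alkene. A benzyl ether is preferred to a more labile arylmethyl ether because it is available on the amino acid from the catalogue (6) and is indifferent to the Lewis acids of the ring-forming sequence.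

**14 ⇒ 11 (through 13 and 12).** A carbonyl is added back at C9. This is the one non-productive operation of the plan: reduction, thioacylation and radical deoxygenation in the forward sense. The radical route is chosen over hydrazone-based deoxygenation because an α-alkoxy ketone would open the ring by β-elimination under those conditions.

**11 ⇒ 10 (key disconnection).** The C7–C8 bond of oxolan-3-one 11 is cut and the C7–O bond to the enol oxygen is restored, giving 4-methylene-1,3-dioxolane 10. Against ether-forming closures (displacement at C7 or C10, or epoxide opening), this cut needs no leaving group on a stereocentre flanked by oxygen. It also allows the two halves to be joined by simple acetalisation. Only C7 is created, and it is set by C10 through the cis preference of the rearrangement; the acetal configuration of 10 is irrelevant. The forward reaction must ionise on the enol-ether side, recombine through carbon, and leave benzyl and silyl ethers and C10 untouched.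

**10 ⇒ 9 ⇒ 7 + 5 (through 8).** The exocyclic methylene of 10 is cut back to the lactone carbonyl of dioxolanone 9 (titanium methylenation forward). The two acetal C–O bonds of 9 are then cut to hydroxy acid 7 and aldehyde 5, joined through the bis-silyl derivative 8. This is the point of convergence: two chiral-pool pieces of five and six carbons meet in one step and carry all four pre-set stereocentres.

**7 ⇒ 6 and 5 ⇒ 4 ⇒ 3 ⇒ 2 ⇒ 1.** Acid 7 comes from O-benzyl-D-threonine 6 by diazotisation with retention. Aldehyde 5 comes from alcohol 4 by oxidation; 4 from tris-silyl ether 3 by selective primary desilylation; 3 from triol 2; and 2 from 2-deoxy-L-ribose 1 by one-carbon olefination of its masked aldehyde. Sugar 1 already holds the anti C5/C6 diol and the C4 methylene. It is preferred to building C5 by diastereoselective allylation of a shorter chiral aldehyde because no new stereocentre is made and no chiral reagent is needed.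

## Roads not taken

**Alternative 1:** The cut is at C6–C7 and C10–C11, traced to a zinc-mediated [4+3] cycloaddition of furan A1 with the oxyallyl cation from the tetrabromoketone A2, followed by reductive debromination to the meso bicyclic ketone A3. The furan carbons become C7–C10 and its oxygen the oxolane oxygen; the three-carbon bridge supplies C6, the future C5 (the ketone carbon) and C11.
- Merits: the oxygen bridge makes the 2,5-cis geometry certain; two C–C bonds and the ring form in one step from very cheap achiral materials; after hydrogenation C8 and C9 are already methylene groups, so no deoxygenation is needed. In these respects it is better than the chosen plan, which gets cis selectivity only from a conformational preference and spends three steps on removing the C9 oxygen.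
- Weak points: A3 is meso, so absolute configuration must come from a desymmetrisation. The methyl C12, the C6 oxygen and the C11 oxygen must then be introduced one by one on the bicycle. The oxidative cleavage of the ketone–C11 bond that reveals O11 has to distinguish two α-carbons of similar migrating ability once C6 is oxygenated. C5 emerges as a carboxyl carbon, so its stereocentre and C1–C4 still need an asymmetric allylation.
- Comparison: only the two ring stereocentres come from the key step; the other three and the absolute sense come later. The chosen plan buys four of five stereocentres and the absolute configuration in 1 and 6, and makes only C7.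

**Alternative 2:** The cut is at O–C10 and C11–O. In the forward step the C6,C7-diol of the lactone-bearing E-alkene A4 forms an osmate ester, and the metal adds O7 and an oxo ligand syn across C10=C11 to give the deacyl target A5 directly.
- Merits: this is the most direct road. The ring, C10 and C11 form in one stereospecific step (E-alkene gives threo, the chelated transition state gives the cis ring), with no protecting groups and no surplus oxygen at C9. It is shorter than the chosen plan and its stereochemical logic is at least as clean.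
- Weak points: the conjugated lactone alkene is exposed to the osmium oxidant, and its survival depends on intramolecular delivery outrunning intermolecular dihydroxylation. A5 has two free secondary hydroxyls, O6 and O11, and the final acylation with acid 20 must select O11 on steric grounds alone.
- Comparison: the chosen plan sets against the shorter route an unambiguous differentiation of O11 (benzyl) from O6 (silyl) from compound 6 onward, and an endgame in which the lactone never meets an oxidant.

**Alternative 3:** The cut is at O–C1 and C1–C2 of the lactone. Iron-carbonyl-mediated opening of the vinyl epoxide A6 at the allylic carbon C4, followed by carbonylative closure under pressure, gives the β,γ-unsaturated lactone A7, which must then be isomerised into conjugation.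
- Merits: C1 comes from the carbonylation, C5 keeps the epoxide configuration, and the cis ring alkene follows from the ring, so the Z-olefination question of step 14 does not arise. On that one point it is better than the chosen plan.
- Weak points: this is an endgame tactic and leaves the oxolane problem unsolved. It needs stoichiometric iron carbonyl and pressure equipment. A6 needs a stereodefined epoxide next to the C6 carbinol. The base-mediated shift of the double bond runs on a substrate prone to β-elimination at C5.
- Comparison: as a lactone construction it competes only with steps 13, 14 and 17, which use standard reagents and are no longer. It could be grafted onto any oxolane synthesis but offers none of its own.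

Key step: step 8

Assumptions: 2-deoxy-L-ribose (1, drawn as its open-chain aldehyde), O-benzyl-D-threonine (6) and 3-(4-methoxyphenyl)prop-2-ynoic acid (19) are taken as catalogue compounds. Carbinol 12 and its thiocarbonyl derivative 13 are carried as mixtures of C9 epimers, since C9 becomes a methylene group in step 11.

## Route

**Step 1**
Reactants: 1 2-deoxy-L-ribose
Product: 2 (2S,3R)-hex-5-ene-1,2,3-triol
Conditions: Ph3PCH3Br (3.5 equiv), KOtBu (3.4 equiv), THF, 0 °C → reflux
Reagents that add atoms: methyltriphenylphosphonium bromide, C[P+](c1ccccc1)(c1ccccc1)c1ccccc1.[Br-]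
Why: Wittig methylenation of the aldehyde form in equilibrium with the lactol; excess ylide carries the hydroxyls as alkoxides. No stereocentre is made: the future C5 and C6 come unchanged from the sugar.

**Step 2**
Reactants: 2 (2S,3R)-hex-5-ene-1,2,3-triol
Product: 3 (4R,5S)-4,5,6-tris(tert-butyldimethylsilyloxy)hex-1-ene
Conditions: TBSOTf (3.6 equiv), 2,6-lutidine, CH2Cl2, 0 °C → rt
Reagents that add atoms: tert-butyldimethylsilyl trifluoromethanesulfonate, CC(C)(C)[Si](C)(C)OS(=O)(=O)C(F)(F)F
Why: Exhaustive silylation; the silyl triflate is used so that the hindered vicinal secondary hydroxyls react completely.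

**Step 3**
Reactants: 3 (4R,5S)-4,5,6-tris(tert-butyldimethylsilyloxy)hex-1-ene
Product: 4 (2S,3R)-2,3-bis(tert-butyldimethylsilyloxy)hex-5-en-1-ol
Conditions: HF·pyridine, pyridine, THF, 0 °C
Reagents that add atoms: none
Why: Selective desilylation: a primary TBS ether is cleaved much faster than secondary ones by buffered HF·pyridine.

**Step 4**
Reactants: 4 (2S,3R)-2,3-bis(tert-butyldimethylsilyloxy)hex-5-en-1-ol
Product: 5 (2R,3R)-2,3-bis(tert-butyldimethylsilyloxy)hex-5-enal
Conditions: Dess–Martin periodinane, NaHCO3, CH2Cl2, 0 °C → rt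
Reagents that add atoms: none
Why: Buffered Dess–Martin oxidation, a standard non-epimerising way to α-silyloxy aldehydes; 5 is used without storage. The descriptor at C2 changes only because the priorities change.

**Step 5**
Reactants: 6 O-benzyl-D-threonine
Product: 7 (2R,3S)-3-(benzyloxy)-2-hydroxybutanoic acid
Conditions: NaNO2, 1 M aq. H2SO4, 0 °C → rt
Reagents that add atoms: water, O
Why: Diazotisation of an α-amino acid; the carboxylate displaces N2 to an α-lactone that water opens, so two inversions give net retention at the future C10. The benzyl ether keeps the β-oxygen from taking part.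

**Step 6**
Reactants: 7 (2R,3S)-3-(benzyloxy)-2-hydroxybutanoic acid; 5 (2R,3R)-2,3-bis(tert-butyldimethylsilyloxy)hex-5-enal
Product: 9 (2R,5R)-5-[(1S)-1-(benzyloxy)ethyl]-2-[(1R,2R)-1,2-bis(tert-butyldimethylsilyloxy)pent-4-en-1-yl]-1,3-dioxolan-4-one, via bis-trimethylsilyl derivative 8 (not isolated)
Conditions: (Me3Si)2NH, CH2Cl2, rt, then evaporation; 5, TMSOTf (0.2 equiv), CH2Cl2, −78 °C
Reagents that add atoms: none
Why: Silyl-mediated acetalisation of a bis-silylated α-hydroxy acid with an aldehyde under catalytic TMSOTf (Noyori-type conditions, established for 1,3-dioxolan-4-ones); it runs at −78 °C without protic acid, which protects the α-silyloxy stereocentre of 5. The cis acetal should predominate, but the acetal configuration is erased in step 8.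

**Step 7**
Reactants: 9 (2R,5R)-5-[(1S)-1-(benzyloxy)ethyl]-2-[(1R,2R)-1,2-bis(tert-butyldimethylsilyloxy)pent-4-en-1-yl]-1,3-dioxolan-4-one
Product: 10 (2R,4R)-4-[(1S)-1-(benzyloxy)ethyl]-2-[(1R,2R)-1,2-bis(tert-butyldimethylsilyloxy)pent-4-en-1-yl]-5-methylidene-1,3-dioxolane
Conditions: Cp2TiMe2 (2.5 equiv), toluene, 65 °C, dark
Reagents that add atoms: dimethyltitanocene, [CH3-].[CH3-].[Ti+4].c1cc[cH-]c1.c1cc[cH-]c1
Why: Petasis methylenation of a lactone carbonyl through Cp2Ti=CH2; the reagent is non-basic, so the acetal and C10 are untouched, and ethers and the terminal alkene are tolerated. The enol acetal is filtered through basic alumina and used directly.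

**Step 8**
Reactants: 10 (2R,4R)-4-[(1S)-1-(benzyloxy)ethyl]-2-[(1R,2R)-1,2-bis(tert-butyldimethylsilyloxy)pent-4-en-1-yl]-5-methylidene-1,3-dioxolane
Product: 11 (2R,5R)-2-[(1S)-1-(benzyloxy)ethyl]-5-[(1S,2R)-1,2-bis(tert-butyldimethylsilyloxy)pent-4-en-1-yl]oxolan-3-one
Conditions: Me2AlCl (2.2 equiv), CH2Cl2, −78 → −30 °C
Reagents that add atoms: none
Why: Petasis–Ferrier rearrangement in its 4-methylene-1,3-dioxolane form. Me2AlCl binds the enol-ether oxygen and the C7–O bond on that side ionises, giving an oxocarbenium ion at C7 stabilised by the other ring oxygen and an aluminium enolate C9(OAl)=C8H2 that stays tethered through C10. The enolate carbon C8 then adds to C7 in a formally 5-endo-trig (enol-endo) closure, feasible because the cation–enolate pair is a stepwise, loosely held species; this forms C7–C8 and the oxolane ring and leaves the former lactone carbon as the C9 ketone. C7 is the only new stereocentre: the acetal configuration is lost on ionisation, and C10 directs recombination through an envelope in which the E-oxocarbenium substituent and the C10 side chain are both pseudo-equatorial, which gives the 2,5-cis ring. The step needs ionisation on the enol-ether side (the enolate is the better leaving group), cis selectivity (from C10) and an intact C10 (the enolate is formed only towards the exocyclic methylene). Benzyl and TBS ethers and the terminal alkene are inert to Me2AlCl at low temperature. The closest known reactions are the aluminium-promoted conversions of 2,5-disubstituted 4-methylene-1,3-dioxolanes into cis-2,5-disubstituted oxolan-3-ones and oxolan-3-ols.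

**Step 9**
Reactants: 11 (2R,5R)-2-[(1S)-1-(benzyloxy)ethyl]-5-[(1S,2R)-1,2-bis(tert-butyldimethylsilyloxy)pent-4-en-1-yl]oxolan-3-one
Product: 12 2,5-cis-2-[(1S)-1-(benzyloxy)ethyl]-5-[(1S,2R)-1,2-bis(tert-butyldimethylsilyloxy)pent-4-en-1-yl]oxolan-3-ol (ring configuration as in 11; both C9 epimers)
Conditions: NaBH4, MeOH, 0 °C
Reagents that add atoms: none
Why: Borohydride reduction of a ketone under conditions too mild to epimerise C10; the configuration of the new carbinol does not matter because C9 becomes CH2 in step 11.

**Step 10**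
Reactants: 12 2,5-cis-2-[(1S)-1-(benzyloxy)ethyl]-5-[(1S,2R)-1,2-bis(tert-butyldimethylsilyloxy)pent-4-en-1-yl]oxolan-3-ol
Product: 13 O-{2,5-cis-2-[(1S)-1-(benzyloxy)ethyl]-5-[(1S,2R)-1,2-bis(tert-butyldimethylsilyloxy)pent-4-en-1-yl]oxolan-3-yl} 1H-imidazole-1-carbothioate (both C9 epimers)
Conditions: 1,1'-thiocarbonyldiimidazole, DMAP (cat.), toluene, 80 °C
Reagents that add atoms: 1,1'-thiocarbonyldiimidazole, S=C(n1ccnc1)n1ccnc1
Why: Thioacylation of a secondary alcohol for the Barton–McCombie reaction; neutral conditions avoid an alkoxide and with it any silyl migration.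

**Step 11**
Reactants: 13 O-{2,5-cis-2-[(1S)-1-(benzyloxy)ethyl]-5-[(1S,2R)-1,2-bis(tert-butyldimethylsilyloxy)pent-4-en-1-yl]oxolan-3-yl} 1H-imidazole-1-carbothioate
Product: 14 (2S,5R)-2-[(1S)-1-(benzyloxy)ethyl]-5-[(1S,2R)-1,2-bis(tert-butyldimethylsilyloxy)pent-4-en-1-yl]oxolane
Conditions: Bu3SnH, AIBN (cat.), toluene, 100 °C
Reagents that add atoms: none
Why: Barton–McCombie deoxygenation; the secondary C9 radical is trapped by the stannane much faster than it could cyclise 7-exo onto the remote terminal alkene, and alkoxy groups β to a radical do not fragment. C7 and C10 are not involved.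

**Step 12**
Reactants: 14 (2S,5R)-2-[(1S)-1-(benzyloxy)ethyl]-5-[(1S,2R)-1,2-bis(tert-butyldimethylsilyloxy)pent-4-en-1-yl]oxolane
Product: 15 (1S)-1-{(2S,5R)-5-[(1S,2R)-1,2-bis(tert-butyldimethylsilyloxy)pent-4-en-1-yl]oxolan-2-yl}ethan-1-ol
Conditions: lithium 4,4'-di-tert-butylbiphenylide (LiDBB), THF, −78 °C; aq. NH4Cl
Reagents that add atoms: none
Why: Reductive debenzylation by an arene radical anion; an isolated terminal alkene, TBS ethers and the ring ether are not reduced at −78 °C. The titration end point (persistent green colour) limits excess reagent.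

**Step 13**
Reactants: 15 (1S)-1-{(2S,5R)-5-[(1S,2R)-1,2-bis(tert-butyldimethylsilyloxy)pent-4-en-1-yl]oxolan-2-yl}ethan-1-ol
Product: 17 (3R,4S)-3,4-bis(tert-butyldimethylsilyloxy)-4-{(2R,5S)-5-[(1S)-1-hydroxyethyl]oxolan-2-yl}butanal, via secondary ozonide 16 (not isolated)
Conditions: O3, CH2Cl2, −78 °C; PPh3, −78 °C → rt
Reagents that add atoms: ozone, [O-][O+]=O
Why: Ozonolysis of the only C=C bond with reductive work-up; the free secondary hydroxyl and the silyl ethers are inert. The β-silyloxy aldehyde is taken on crude.

**Step 14**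
Reactants: 17 (3R,4S)-3,4-bis(tert-butyldimethylsilyloxy)-4-{(2R,5S)-5-[(1S)-1-hydroxyethyl]oxolan-2-yl}butanal
Product: 18 methyl (2Z,5R,6S)-5,6-bis(tert-butyldimethylsilyloxy)-6-{(2R,5S)-5-[(1S)-1-hydroxyethyl]oxolan-2-yl}hex-2-enoate
Conditions: (CF3CH2O)2P(O)CH2CO2Me, KN(SiMe3)2, 18-crown-6, THF, −78 °C
Reagents that add atoms: methyl bis(2,2,2-trifluoroethyl)phosphonoacetate, COC(=O)CP(=O)(OCC(F)(F)F)OCC(F)(F)F
Why: Still–Gennari olefination; fast, irreversible elimination from the trifluoroethyl phosphonate adduct gives the Z-enoate under kinetic control. The stabilised anion deprotonates neither the free C11 hydroxyl nor the β-silyloxy aldehyde.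

**Step 15**
Reactants: 19 3-(4-methoxyphenyl)prop-2-ynoic acid
Product: 20 (2Z)-3-(4-methoxyphenyl)prop-2-enoic acid
Conditions: H2 (1 atm), Pd/CaCO3 poisoned with Pb(OAc)2 (Lindlar catalyst), quinoline, EtOAc, rt, dark
Reagents that add atoms: none
Why: Lindlar semi-hydrogenation; syn delivery of H2 to the alkyne gives the Z-cinnamic acid, the classical route to cis-cinnamic acids.

**Step 16**
Reactants: 18 methyl (2Z,5R,6S)-5,6-bis(tert-butyldimethylsilyloxy)-6-{(2R,5S)-5-[(1S)-1-hydroxyethyl]oxolan-2-yl}hex-2-enoate; 20 (2Z)-3-(4-methoxyphenyl)prop-2-enoic acid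
Product: 21 methyl (2Z,5R,6S)-5,6-bis(tert-butyldimethylsilyloxy)-6-{(2R,5S)-5-[(1S)-1-{[(2Z)-3-(4-methoxyphenyl)prop-2-enoyl]oxy}ethyl]oxolan-2-yl}hex-2-enoate
Conditions: DCC, DMAP (cat.), CH2Cl2, 0 °C → rt, dark
Reagents that add atoms: none
Why: Steglich esterification of the only free hydroxyl; low temperature, catalytic DMAP and exclusion of light are chosen to keep the Z geometry of the acyl donor. C11 is acylated with retention.

**Step 17**
Reactants: 21 methyl (2Z,5R,6S)-5,6-bis(tert-butyldimethylsilyloxy)-6-{(2R,5S)-5-[(1S)-1-{[(2Z)-3-(4-methoxyphenyl)prop-2-enoyl]oxy}ethyl]oxolan-2-yl}hex-2-enoate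
Product: 23 (1S)-1-{(2S,5R)-5-[(S)-hydroxy[(2R)-6-oxo-3,6-dihydro-2H-pyran-2-yl]methyl]oxolan-2-yl}ethyl (2Z)-3-(4-methoxyphenyl)prop-2-enoate, via dihydroxy Z-enoate 22 (not isolated)
Conditions: 48% aq. HF, MeCN, 0 °C → rt
Reagents that add atoms: none
Why: Acidic fluoride desilylation followed by spontaneous lactonisation: the C5 hydroxyl of the Z-configured δ-hydroxy enoate closes the six-membered lactone with loss of methanol, whereas O6 could only form a seven-membered ring. Acid, not basic fluoride, avoids oxa-Michael addition of O6, acyl migration and cinnamate isomerisation.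

## Compound list

1 | 2-deoxy-L-ribose (open-chain form: (3R,4S)-3,4,5-trihydroxypentanal) | O=CC[C@@H](O)[C@@H](O)CO | starting material
2 | (2S,3R)-hex-5-ene-1,2,3-triol | C=CC[C@@H](O)[C@@H](O)CO | intermediate
3 | (4R,5S)-4,5,6-tris(tert-butyldimethylsilyloxy)hex-1-ene | C=CC[C@@H](O[Si](C)(C)C(C)(C)C)[C@@H](O[Si](C)(C)C(C)(C)C)CO[Si](C)(C)C(C)(C)C | intermediate
4 | (2S,3R)-2,3-bis(tert-butyldimethylsilyloxy)hex-5-en-1-ol | C=CC[C@@H](O[Si](C)(C)C(C)(C)C)[C@@H](O[Si](C)(C)C(C)(C)C)CO | intermediate
5 | (2R,3R)-2,3-bis(tert-butyldimethylsilyloxy)hex-5-enal | C=CC[C@@H](O[Si](C)(C)C(C)(C)C)[C@@H](O[Si](C)(C)C(C)(C)C)C=O | intermediate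
6 | O-benzyl-D-threonine, (2R,3S)-2-amino-3-(benzyloxy)butanoic acid | C[C@H](OCc1ccccc1)[C@@H](N)C(=O)O | starting material
7 | (2R,3S)-3-(benzyloxy)-2-hydroxybutanoic acid | C[C@H](OCc1ccccc1)[C@@H](O)C(=O)O | intermediate
8 | trimethylsilyl (2R,3S)-3-(benzyloxy)-2-(trimethylsilyloxy)butanoate | C[C@H](OCc1ccccc1)[C@@H](O[Si](C)(C)C)C(=O)O[Si](C)(C)C | intermediate (not isolated)
9 | (2R,5R)-5-[(1S)-1-(benzyloxy)ethyl]-2-[(1R,2R)-1,2-bis(tert-butyldimethylsilyloxy)pent-4-en-1-yl]-1,3-dioxolan-4-one (2,5-cis) | C[C@H](OCc1ccccc1)[C@H]1O[C@@H]([C@H](O[Si](C)(C)C(C)(C)C)[C@H](O[Si](C)(C)C(C)(C)C)CC=C)OC1=O | intermediate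
10 | (2R,4R)-4-[(1S)-1-(benzyloxy)ethyl]-2-[(1R,2R)-1,2-bis(tert-butyldimethylsilyloxy)pent-4-en-1-yl]-5-methylidene-1,3-dioxolane | C[C@H](OCc1ccccc1)[C@H]1O[C@@H]([C@H](O[Si](C)(C)C(C)(C)C)[C@H](O[Si](C)(C)C(C)(C)C)CC=C)OC1=C | intermediate
11 | (2R,5R)-2-[(1S)-1-(benzyloxy)ethyl]-5-[(1S,2R)-1,2-bis(tert-butyldimethylsilyloxy)pent-4-en-1-yl]oxolan-3-one (2,5-cis) | C[C@H](OCc1ccccc1)[C@H]1O[C@@H]([C@H](O[Si](C)(C)C(C)(C)C)[C@H](O[Si](C)(C)C(C)(C)C)CC=C)CC1=O | intermediate
12 | 2,5-cis-2-[(1S)-1-(benzyloxy)ethyl]-5-[(1S,2R)-1,2-bis(tert-butyldimethylsilyloxy)pent-4-en-1-yl]oxolan-3-ol (ring configuration as in 11; C9 carbinol as both epimers) | C[C@H](OCc1ccccc1)[C@H]1O[C@@H]([C@H](O[Si](C)(C)C(C)(C)C)[C@H](O[Si](C)(C)C(C)(C)C)CC=C)CC1O | intermediate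
13 | O-(oxolan-3-yl) 1H-imidazole-1-carbothioate of 12 (both C9 epimers) | C[C@H](OCc1ccccc1)[C@H]1O[C@@H]([C@H](O[Si](C)(C)C(C)(C)C)[C@H](O[Si](C)(C)C(C)(C)C)CC=C)CC1OC(=S)n1ccnc1 | intermediate
14 | (2S,5R)-2-[(1S)-1-(benzyloxy)ethyl]-5-[(1S,2R)-1,2-bis(tert-butyldimethylsilyloxy)pent-4-en-1-yl]oxolane | C[C@H](OCc1ccccc1)[C@@H]1CC[C@H]([C@H](O[Si](C)(C)C(C)(C)C)[C@H](O[Si](C)(C)C(C)(C)C)CC=C)O1 | intermediate
15 | (1S)-1-{(2S,5R)-5-[(1S,2R)-1,2-bis(tert-butyldimethylsilyloxy)pent-4-en-1-yl]oxolan-2-yl}ethan-1-ol | C[C@H](O)[C@@H]1CC[C@H]([C@H](O[Si](C)(C)C(C)(C)C)[C@H](O[Si](C)(C)C(C)(C)C)CC=C)O1 | intermediate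
16 | secondary ozonide (3-substituted 1,2,4-trioxolane) of 15, trioxolane carbon unassigned | C[C@H](O)[C@@H]1CC[C@H]([C@H](O[Si](C)(C)C(C)(C)C)[C@H](O[Si](C)(C)C(C)(C)C)CC2OCOO2)O1 | intermediate (not isolated)
17 | (3R,4S)-3,4-bis(tert-butyldimethylsilyloxy)-4-{(2R,5S)-5-[(1S)-1-hydroxyethyl]oxolan-2-yl}butanal | C[C@H](O)[C@@H]1CC[C@H]([C@H](O[Si](C)(C)C(C)(C)C)[C@H](O[Si](C)(C)C(C)(C)C)CC=O)O1 | intermediate
18 | methyl (2Z,5R,6S)-5,6-bis(tert-butyldimethylsilyloxy)-6-{(2R,5S)-5-[(1S)-1-hydroxyethyl]oxolan-2-yl}hex-2-enoate | C[C@H](O)[C@@H]1CC[C@H]([C@H](O[Si](C)(C)C(C)(C)C)[C@H](O[Si](C)(C)C(C)(C)C)C/C=C\C(=O)OC)O1 | intermediate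
19 | 3-(4-methoxyphenyl)prop-2-ynoic acid | COc1ccc(C#CC(=O)O)cc1 | starting material
20 | (2Z)-3-(4-methoxyphenyl)prop-2-enoic acid | COc1ccc(/C=C\C(=O)O)cc1 | intermediate
21 | methyl (2Z,5R,6S)-5,6-bis(tert-butyldimethylsilyloxy)-6-{(2R,5S)-5-[(1S)-1-{[(2Z)-3-(4-methoxyphenyl)prop-2-enoyl]oxy}ethyl]oxolan-2-yl}hex-2-enoate | COc1ccc(/C=C\C(=O)O[C@@H](C)[C@@H]2CC[C@H]([C@H](O[Si](C)(C)C(C)(C)C)[C@H](O[Si](C)(C)C(C)(C)C)C/C=C\C(=O)OC)O2)cc1 | intermediate
22 | methyl (2Z,5R,6R)-5,6-dihydroxy-6-{(2R,5S)-5-[(1S)-1-{[(2Z)-3-(4-methoxyphenyl)prop-2-enoyl]oxy}ethyl]oxolan-2-yl}hex-2-enoate | COc1ccc(/C=C\C(=O)O[C@@H](C)[C@@H]2CC[C@H]([C@H](O)[C@H](O)C/C=C\C(=O)OC)O2)cc1 | intermediate (not isolated)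
23 | (1S)-1-{(2S,5R)-5-[(S)-hydroxy[(2R)-6-oxo-3,6-dihydro-2H-pyran-2-yl]methyl]oxolan-2-yl}ethyl (2Z)-3-(4-methoxyphenyl)prop-2-enoate | COc1ccc(/C=C\C(=O)O[C@@H](C)[C@@H]2CC[C@H]([C@H](O)[C@H]3CC=CC(=O)O3)O2)cc1 | target

## Step count and least certain steps

Total: 17 steps. Longest linear sequence: 15 steps from 1 (steps 1–4, 6–14, 16, 17). Acid 7 joins after one step and acid 20 after one step.

**Step 8 (key step).** The silyloxy group on C6 is inductively withdrawing and bulky. It may slow ionisation towards the C7 oxocarbenium ion so that the acetal fragments back to its components instead of recombining, and it may distort the envelope that gives the cis ring, lowering the cis preference. Fallback, setting out from 5 and 7 and returning at 14: the ring is closed through O–C7 instead, and C9 never carries oxygen.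
- Aldehyde 5 is homologated with dimethyl (1-diazo-2-oxopropyl)phosphonate and K2CO3 in MeOH to the alkyne (3S,4R)-3,4-bis(tert-butyldimethylsilyloxy)hept-6-en-1-yne F1.
- Acid 7 is reduced with LiAlH4 to (2S,3S)-3-(benzyloxy)butane-1,2-diol F2, which is closed with PPh3 and diisopropyl azodicarboxylate to (2S)-2-[(1S)-1-(benzyloxy)ethyl]oxirane F3, with retention at the secondary carbinol.
- The lithium acetylide of F1 (n-BuLi, then BF3·OEt2, THF, −78 °C) opens F3 at its terminal carbon to the homopropargylic alcohol (2S,3S,7S,8R)-2-(benzyloxy)-7,8-bis(tert-butyldimethylsilyloxy)undec-10-en-5-yn-3-ol F4.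
- F4 is cycloisomerised 5-endo-dig with Ph3PAuCl/AgOTf to (2S)-2-[(1S)-1-(benzyloxy)ethyl]-5-[(1R,2R)-1,2-bis(tert-butyldimethylsilyloxy)pent-4-en-1-yl]-2,3-dihydrofuran F5.
- F5 is reduced with Et3SiH and CF3CO2H in CH2Cl2 at −78 °C through the C7 oxocarbenium ion. Hydride is expected to enter on the face opposite the C10 side chain, giving the cis ring of 14; this selectivity is less secure than that of the rearrangement.

**Step 6.** The α-silyloxy aldehyde 5 may epimerise at the future C6 or lose silyl groups before it is captured, or the condensation may stall because both partners are hindered. Fallback, setting out from 5 and returning at 9: the free aldehyde is replaced by a non-enolisable acetal donor. Aldehyde 5 is converted with trimethyl orthoformate and pyridinium p-toluenesulfonate in MeOH into the dimethyl acetal (4R,5R)-4,5-bis(tert-butyldimethylsilyloxy)-6,6-dimethoxyhex-1-ene F6. F6 undergoes acetal exchange with the bis-silyl derivative 8 under TMSOTf in CH2Cl2 at −78 °C to give 9.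

**Step 12.** Electron transfer may not stop at the benzyl ether: excess radical anion could reduce or isomerise the terminal alkene, and debenzylation could be incomplete if the reagent is under-dosed. Fallback, setting out from 14 and returning at 17: the alkene is removed before the benzyl group.
- Ozonolysis of 14 with NaBH4 work-up gives (3R,4S)-4-{(2R,5S)-5-[(1S)-1-(benzyloxy)ethyl]oxolan-2-yl}-3,4-bis(tert-butyldimethylsilyloxy)butan-1-ol F7.
- Hydrogenolysis (H2, Pd/C, EtOAc) gives the diol (3R,4S)-3,4-bis(tert-butyldimethylsilyloxy)-4-{(2R,5S)-5-[(1S)-1-hydroxyethyl]oxolan-2-yl}butan-1-ol F8.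
- Primary-selective oxidation with TEMPO and PhI(OAc)2 gives aldehyde 17.

**Step 16.** The activated Z-cinnamoyl donor may isomerise to the E form through reversible conjugate addition of the acyl-transfer catalyst, and acylation of the hindered C11 hydroxyl may be slow enough for N-acylurea formation to compete. Fallback, setting out from 18 and returning at 21: the Z double bond is built on the substrate. Alcohol 18 is esterified (DCC, DMAP) with (diphenoxyphosphoryl)acetic acid to the phosphonoacetate F9. An Ando-type Z-selective olefination of F9 with 4-methoxybenzaldehyde (NaH, THF, −78 → 0 °C) gives 21.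

## Further compounds

F1 | step 8 | (3S,4R)-3,4-bis(tert-butyldimethylsilyloxy)hept-6-en-1-yne | C=CC[C@@H](O[Si](C)(C)C(C)(C)C)[C@@H](O[Si](C)(C)C(C)(C)C)C#C
F2 | step 8 | (2S,3S)-3-(benzyloxy)butane-1,2-diol | C[C@H](OCc1ccccc1)[C@@H](O)CO
F3 | step 8 | (2S)-2-[(1S)-1-(benzyloxy)ethyl]oxirane | C[C@H](OCc1ccccc1)[C@@H]1CO1
F4 | step 8 | (2S,3S,7S,8R)-2-(benzyloxy)-7,8-bis(tert-butyldimethylsilyloxy)undec-10-en-5-yn-3-ol | C[C@H](OCc1ccccc1)[C@@H](O)CC#C[C@H](O[Si](C)(C)C(C)(C)C)[C@H](O[Si](C)(C)C(C)(C)C)CC=C
F5 | step 8 | (2S)-2-[(1S)-1-(benzyloxy)ethyl]-5-[(1R,2R)-1,2-bis(tert-butyldimethylsilyloxy)pent-4-en-1-yl]-2,3-dihydrofuran | C[C@H](OCc1ccccc1)[C@@H]1CC=C(O1)[C@H](O[Si](C)(C)C(C)(C)C)[C@H](O[Si](C)(C)C(C)(C)C)CC=C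
F6 | step 6 | (4R,5R)-4,5-bis(tert-butyldimethylsilyloxy)-6,6-dimethoxyhex-1-ene | C=CC[C@@H](O[Si](C)(C)C(C)(C)C)[C@@H](O[Si](C)(C)C(C)(C)C)C(OC)OC
F7 | step 12 | (3R,4S)-4-{(2R,5S)-5-[(1S)-1-(benzyloxy)ethyl]oxolan-2-yl}-3,4-bis(tert-butyldimethylsilyloxy)butan-1-ol | C[C@H](OCc1ccccc1)[C@@H]1CC[C@H]([C@H](O[Si](C)(C)C(C)(C)C)[C@H](O[Si](C)(C)C(C)(C)C)CCO)O1
F8 | step 12 | (3R,4S)-3,4-bis(tert-butyldimethylsilyloxy)-4-{(2R,5S)-5-[(1S)-1-hydroxyethyl]oxolan-2-yl}butan-1-ol | C[C@H](O)[C@@H]1CC[C@H]([C@H](O[Si](C)(C)C(C)(C)C)[C@H](O[Si](C)(C)C(C)(C)C)CCO)O1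
F9 | step 16 | methyl (2Z,5R,6S)-5,6-bis(tert-butyldimethylsilyloxy)-6-{(2R,5S)-5-[(1S)-1-{[(diphenoxyphosphoryl)acetyl]oxy}ethyl]oxolan-2-yl}hex-2-enoate | O=C(CP(=O)(Oc1ccccc1)Oc1ccccc1)O[C@@H](C)[C@@H]1CC[C@H]([C@H](O[Si](C)(C)C(C)(C)C)[C@H](O[Si](C)(C)C(C)(C)C)C/C=C\C(=O)OC)O1
A1 | alternative 1 | furan | c1ccoc1
A2 | alternative 1 | 1,1,3,3-tetrabromopropan-2-one | O=C(C(Br)Br)C(Br)Br
A3 | alternative 1 | meso-8-oxabicyclo[3.2.1]oct-6-en-3-one | O=C1C[C@@H]2C=C[C@H](C1)O2
A4 | alternative 2 | (6R)-6-[(1S,2R,5E)-1,2-dihydroxyhept-5-en-1-yl]-5,6-dihydro-2H-pyran-2-one | C/C=C/CC[C@@H](O)[C@H](O)[C@H]1CC=CC(=O)O1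
A5 | alternative 2 | (6R)-6-{(S)-hydroxy[(2R,5S)-5-[(1S)-1-hydroxyethyl]oxolan-2-yl]methyl}-5,6-dihydro-2H-pyran-2-one | O[C@@H](C)[C@@H]1CC[C@H]([C@H](O)[C@H]2CC=CC(=O)O2)O1
A6 | alternative 3 | (2S,5R)-2-[(1S)-1-(tert-butyldimethylsilyloxy)ethyl]-5-[(S)-(tert-butyldimethylsilyloxy)(trans-3-ethenyloxiran-2-yl)methyl]oxolane | CC(C)(C)[Si](C)(C)O[C@@H](C)[C@@H]1CC[C@H]([C@H](O[Si](C)(C)C(C)(C)C)[C@@H]2O[C@H]2C=C)O1
A7 | alternative 3 | (6R)-6-{(S)-(tert-butyldimethylsilyloxy)[(2R,5S)-5-[(1S)-1-(tert-butyldimethylsilyloxy)ethyl]oxolan-2-yl]methyl}-3,6-dihydro-2H-pyran-2-one | CC(C)(C)[Si](C)(C)O[C@@H](C)[C@@H]1CC[C@H]([C@H](O[Si](C)(C)C(C)(C)C)[C@H]2C=CCC(=O)O2)O1
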